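**Plan**

- **Cuts:** The C7 silyl ether goes first. The benzene ring (ring A) is then taken apart at C4a–C5, C5–C6, C7–C8 and C8–C8a. This leaves 2-(2-diazopropanoyl)-6-tricosyl-4-pyranone and 1-(triisopropylsilyloxy)propyne. The pyranone (ring B) is cut at O1–C8a and C4a–C8a (oxalate unit), and the chain at C1'–C2'.
- **Enabling feature:** Ring A carries OH at C5, CH3 at C6, O at C7 and CH3 at C8, and shares its C4a=C8a edge with ring B. This pattern is what a vinylketene leaves when it takes up an ynol ether: ketene C=O becomes C5–OH, the ketene α-carbon becomes C8, the ring B C=C serves as the vinyl group, and the alkyne supplies C6 and C7.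
- **Forward order:** The chain comes first (acetylacetone dianion plus docosyl bromide). Ring B comes second (oxalate acylation, acid cyclodehydration). The acid chloride is then treated with diazoethane, ring A is closed last, and the silyl group is removed.
- **Stereochemistry:** The target has no stereocentre and no configured double bond, so nothing has to be set.

Key step: step 8

Assumption: the side chain is read as unbranched tricosyl (C23); di- and tricarbonyl compounds are drawn as keto tautomers and lithium enolates as ion pairs.

**Step 1**
Reactants: 1 acetylacetone (pentane-2,4-dione); 2 docosyl bromide (1-bromodocosane)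
Product: 4 heptacosane-2,4-dione, via dilithium dianion of acetylacetone 3 (not isolated)
Conditions: LiN(i-Pr)2 (2.1 equiv), THF, 0 °C; 2, THF, 0 °C to rt; aq. HCl
Reagents that add atoms: none
Why: γ-Alkylation of a β-diketone dianion: in 3 the terminal carbanion is far more nucleophilic than the delocalised central position, so the primary bromide is displaced (SN2) only at the former methyl carbon and the unbranched C23 chain is completed.

**Step 2**
Reactants: 4 heptacosane-2,4-dione; 5 diethyl oxalate
Product: 7 ethyl 2,4,6-trioxononacosanoate, via dilithium dianion of heptacosane-2,4-dione 6 (not isolated)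
Conditions: LiN(i-Pr)2 (2.1 equiv), THF, 0 °C; cannulate into 5 (3 equiv), THF, −78 °C; aq. HCl, −78 °C to rt
Reagents that add atoms: none
Why: Terminal acylation of a β-diketone dianion by an ester (Claisen-type condensation): the second deprotonation of 4 takes place at the CH3 group rather than at the chain CH2, and running 6 into cold excess oxalate keeps the dianion from being protonated by the more acidic product or from meeting an already acylated molecule.

**Step 3**
Reactants: 7 ethyl 2,4,6-trioxononacosanoate
Product: 9 4-oxo-6-tricosyl-4H-pyran-2-carboxylic acid, via ethyl 4-oxo-6-tricosyl-4H-pyran-2-carboxylate 8 (not isolated)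
Conditions: conc. aq. HCl, AcOH, reflux
Reagents that add atoms: water, O
Why: Acid-catalysed cyclodehydration of a 1,3,5-tricarbonyl chain to a 4-pyranone (6-exo-trig attack of the enol oxygen at C6 on the C2 ketone, then loss of water) is the classical entry to pyranone-2-carboxylates, and hydrolysis of ester 8 in the same acidic medium avoids the ring opening that hydroxide causes in pyranones.

**Step 4**
Reactants: 9 4-oxo-6-tricosyl-4H-pyran-2-carboxylic acid
Product: 10 4-oxo-6-tricosyl-4H-pyran-2-carbonyl chloride
Conditions: (COCl)2, DMF (cat.), CH2Cl2, 0 °C to rt; evaporate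
Reagents that add atoms: oxalyl chloride, O=C(Cl)C(=O)Cl
Why: Acid chloride formation by way of the chloroiminium salt from DMF and oxalyl chloride is routine for chromone- and pyranone-2-carboxylic acids, the ring carbonyl of this electron-poor pyranone being too weak a nucleophile to compete with the carboxyl group.

**Step 5**
Reactants: 11 N-ethyl-N-nitrosourea
Product: 12 diazoethane (ethereal solution)
Conditions: KOH (40% aq.), Et2O, −10 °C; decant, dry over KOH pellets
Reagents that add atoms: none
Why: Base-induced fragmentation of an N-alkyl-N-nitrosourea (hydroxide attacks the carbamoyl carbon, cyanate leaves and the ethyldiazotate loses water) is the standard way to an ethereal diazoalkane solution, which is used at once and never concentrated.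

**Step 6**
Reactants: 10 4-oxo-6-tricosyl-4H-pyran-2-carbonyl chloride; 12 diazoethane
Product: 13 2-(2-diazopropanoyl)-6-tricosyl-4H-pyran-4-one
Conditions: 12 (3 equiv), Et2O–CH2Cl2, −20 to 0 °C
Reagents that add atoms: none
Why: Acylation of a diazoalkane by an acid chloride (the first stage of the Arndt–Eistert sequence, here with diazoethane so that the future C8 methyl group is brought in) needs no base or organometal that could touch the pyranone, the excess diazoethane takes up the HCl, and at low temperature acylation should outrun dipolar cycloaddition to the ring double bonds.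

**Step 7**
Reactants: 14 prop-1-yn-1-yllithium (1-propynyllithium)
Product: 16 triisopropyl(prop-1-yn-1-yloxy)silane, via lithium prop-1-yn-1-olate 15 (not isolated)
Conditions: t-BuOOH (in decane), LiN(SiMe3)2, THF, −78 °C; add 14, −78 to 0 °C; i-Pr3SiOTf, −78 to 0 °C
Reagents that add atoms: tert-butyl hydroperoxide, CC(C)(C)OO; triisopropylsilyl trifluoromethanesulfonate, CC(C)[Si](OS(=O)(=O)C(F)(F)F)(C(C)C)C(C)C
Why: Electrophilic oxygenation of a lithium acetylide by lithium tert-butyl peroxide (attack at the peroxide oxygen, tert-butoxide leaving) gives ynolate 15, which the bulky silyl triflate traps on oxygen to the siloxyalkyne instead of on carbon to a silylketene.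

**Step 8**
Reactants: 13 2-(2-diazopropanoyl)-6-tricosyl-4H-pyran-4-one; 16 triisopropyl(prop-1-yn-1-yloxy)silane
Product: 21 5-hydroxy-6,8-dimethyl-2-tricosyl-7-(triisopropylsilyloxy)-4H-chromen-4-one, via methyl(pyranonyl)ketene 17 (not isolated), via cyclobutenone 18 (not isolated), via dienylketene 19 (not isolated), via cyclohexadienone 20 (not isolated)
Conditions: 16 (2 equiv), hν (400 nm LED), degassed ClCH2CH2Cl, 25 °C; then reflux
Reagents that add atoms: none
Why: Light absorbed by the diazoketone chromophore expels N2 and shifts pyranone C2 from the acyl carbon to the diazo carbon (Wolff rearrangement, the future C8–C8a bond), which gives ketene 17 with its C=C=O unit conjugated to the ring C2=C3 bond. Alkyne 16 adds across the ketene C=C in a [2+2] cycloaddition in which its nucleophilic, methyl-bearing carbon attacks the ketene carbonyl carbon (C5–C6) and its oxygen-bearing carbon joins the ketene α-carbon (C7–C8), so the polarisation of the ynol ether by itself fixes the order OH, CH3, OSi, CH3 around the new ring. On heating, cyclobutenone 18 opens reversibly by four-electron conrotatory electrocyclic cleavage of the bond between its carbonyl and quaternary carbons, and the isomer 19 that holds ketene and pyranonyl group cis is drained off. Ring A closes by six-electron disrotatory electrocyclisation of the ketene carbon onto pyranone C3 (C4a–C5), the only possible terminus because the other neighbour of C2 is the ring oxygen, and enolisation of 20 delivers the phenol, whose hydrogen bond to the C4 carbonyl keeps it from intercepting ketene. The sequence is the diazoketone variant of the Danheiser benzannulation, well established for cycloalkenyl, aryl and five-membered heteroaryl diazoketones in combination with siloxyalkynes, and the pyranone C2=C3 bond is more olefinic than any of those arenes, so the closure costs little. No stereocentre remains (those of 18 and 20 are transient and racemic), and the chemoselectivity needed, decomposition of the diazo group without excitation of the pyranone or of the product chromone, is secured by irradiating near 400 nm where only the diazoketone absorbs.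

**Step 9**
Reactants: 21 5-hydroxy-6,8-dimethyl-2-tricosyl-7-(triisopropylsilyloxy)-4H-chromen-4-one
Product: 22 5,7-dihydroxy-6,8-dimethyl-2-tricosyl-4H-chromen-4-one (target)
Conditions: Bu4NF, AcOH, THF, 0 °C to rt
Reagents that add atoms: none
Why: Fluoride-induced cleavage of a phenolic silyl ether, driven by the strong Si–F bond, is fast even between two ortho methyl groups, and acetic acid protonates the phenoxide so that the chromone never sits in a basic medium.

**Compound list**

1 | acetylacetone (pentane-2,4-dione) | CC(=O)CC(C)=O | starting material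
2 | 1-bromodocosane | CCCCCCCCCCCCCCCCCCCCCCBr | starting material
3 | dilithium dianion of acetylacetone | [Li+].[Li+].C=C([O-])C=C(C)[O-] | intermediate
4 | heptacosane-2,4-dione | CCCCCCCCCCCCCCCCCCCCCCCC(=O)CC(C)=O | intermediate
5 | diethyl oxalate | CCOC(=O)C(=O)OCC | starting material
6 | dilithium dianion of heptacosane-2,4-dione | [Li+].[Li+].C=C([O-])C=C([O-])CCCCCCCCCCCCCCCCCCCCCCC | intermediate
7 | ethyl 2,4,6-trioxononacosanoate | CCCCCCCCCCCCCCCCCCCCCCCC(=O)CC(=O)CC(=O)C(=O)OCC | intermediate
8 | ethyl 4-oxo-6-tricosyl-4H-pyran-2-carboxylate | CCCCCCCCCCCCCCCCCCCCCCCc1cc(=O)cc(C(=O)OCC)o1 | intermediate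
9 | 4-oxo-6-tricosyl-4H-pyran-2-carboxylic acid | CCCCCCCCCCCCCCCCCCCCCCCc1cc(=O)cc(C(=O)O)o1 | intermediate
10 | 4-oxo-6-tricosyl-4H-pyran-2-carbonyl chloride | CCCCCCCCCCCCCCCCCCCCCCCc1cc(=O)cc(C(=O)Cl)o1 | intermediate
11 | N-ethyl-N-nitrosourea | CCN(N=O)C(N)=O | starting material
12 | diazoethane | CC=[N+]=[N-] | intermediate
13 | 2-(2-diazopropanoyl)-6-tricosyl-4H-pyran-4-one | CC(=[N+]=[N-])C(=O)c1cc(=O)cc(CCCCCCCCCCCCCCCCCCCCCCC)o1 | intermediate
14 | prop-1-yn-1-yllithium | CC#C[Li] | starting material
15 | lithium prop-1-yn-1-olate | CC#C[O-].[Li+] | intermediate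
16 | triisopropyl(prop-1-yn-1-yloxy)silane | CC#CO[Si](C(C)C)(C(C)C)C(C)C | intermediate
17 | 2-(4-oxo-6-tricosyl-4H-pyran-2-yl)prop-1-en-1-one (methyl(pyranonyl)ketene) | CC(=C=O)c1cc(=O)cc(CCCCCCCCCCCCCCCCCCCCCCC)o1 | intermediate
18 | 2,4-dimethyl-4-(4-oxo-6-tricosyl-4H-pyran-2-yl)-3-(triisopropylsilyloxy)cyclobut-2-en-1-one (racemic) | CC1=C(O[Si](C(C)C)(C(C)C)C(C)C)C(C)(c2cc(=O)cc(CCCCCCCCCCCCCCCCCCCCCCC)o2)C1=O | intermediate
19 | (3E)-2-methyl-4-(4-oxo-6-tricosyl-4H-pyran-2-yl)-3-(triisopropylsilyloxy)penta-1,3-dien-1-one (ketene and pyranonyl cis) | CC(=C=O)/C(O[Si](C(C)C)(C(C)C)C(C)C)=C(/C)c1cc(=O)cc(CCCCCCCCCCCCCCCCCCCCCCC)o1 | intermediate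
20 | 6,8-dimethyl-2-tricosyl-7-(triisopropylsilyloxy)-4aH-chromene-4,5-dione (racemic) | CCCCCCCCCCCCCCCCCCCCCCCC1=CC(=O)C2C(=O)C(C)=C(O[Si](C(C)C)(C(C)C)C(C)C)C(C)=C2O1 | intermediate
21 | 5-hydroxy-6,8-dimethyl-2-tricosyl-7-(triisopropylsilyloxy)-4H-chromen-4-one | CCCCCCCCCCCCCCCCCCCCCCCc1cc(=O)c2c(O)c(C)c(O[Si](C(C)C)(C(C)C)C(C)C)c(C)c2o1 | intermediate
22 | 5,7-dihydroxy-6,8-dimethyl-2-tricosyl-4H-chromen-4-one | CCCCCCCCCCCCCCCCCCCCCCCc1cc(=O)c2c(O)c(C)c(O)c(C)c2o1 | target

**Total step count:** 9.
**Longest linear sequence:** 7 (steps 1, 2, 3, 4, 6, 8, 9).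

**Steps most likely to fail**

1. **Step 8 (benzannulation).**
   - What may go wrong: a 1,2-hydrogen shift from the methyl group to the carbene centre may outrun migration of the electron-poor pyranonyl group. The ketene may be lost by self-addition before it meets the alkyne. Stray excitation may trigger rearrangement of the pyranone ring.
   - Fallback: it uses neither light nor ketene and builds ring B onto a ready-made ring A by the Mentzer thermal chromone synthesis. It sets out from 2 and comes back at 22. Ethyl acetoacetate is deprotonated twice with LiN(i-Pr)2 in THF to the dilithium dianion of ethyl acetoacetate F1. This dianion is alkylated at its terminal carbon by 2 to give ethyl 3-oxohexacosanoate F2. F2 is heated without solvent at about 240 °C together with purchased 2,4-dimethylbenzene-1,3,5-triol. This acylates the single free ring carbon and closes the pyranone, which should give 22 directly, so step 9 also falls away.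

2. **Step 6 (diazoketone).**
   - What may go wrong: dipolar cycloaddition of excess diazoethane across the doubly activated C2=C3 bond, and hydrochlorination of the diazo group if the diazoalkane runs short.
   - Fallback: the diazo group is brought in by diazo transfer instead of by a diazoalkane. It sets out from 10 and comes back at 13. Compound 10 is treated with MeNH(OMe)·HCl and pyridine in CH2Cl2 to give N-methoxy-N-methyl-4-oxo-6-tricosyl-4H-pyran-2-carboxamide F3. EtMgBr in THF at −78 °C (Weinreb ketone synthesis) converts it into 2-propanoyl-6-tricosyl-4H-pyran-4-one F4. Kinetic deprotonation at the ketone CH2 with LiN(SiMe3)2, followed by CF3CO2CH2CF3, gives 4,4,4-trifluoro-2-methyl-1-(4-oxo-6-tricosyl-4H-pyran-2-yl)butane-1,3-dione F5. This is treated crude with MsN3, Et3N and water in MeCN (detrifluoroacetylative Regitz-type diazo transfer) to reach 13.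

3. **Step 2 (oxalate acylation).**
   - What may go wrong: proton transfer from the more acidic product to unreacted dianion. A second attack on the remaining ester carbonyl is also possible, either by O-cyclisation to a five-membered lactone or by twofold C-acylation.
   - Fallback: a one-sided C2 electrophile at the aldehyde oxidation level is used and oxidised afterwards. It sets out from 6 and comes back at 9. Dianion 6 is acylated with ethyl diethoxyacetate, a non-enolisable monoester, to give 1,1-diethoxynonacosane-2,4,6-trione F6. Aqueous CF3CO2H effects cyclodehydration and acetal hydrolysis to 4-oxo-6-tricosyl-4H-pyran-2-carbaldehyde F7. Pinnick oxidation (NaClO2, NaH2PO4, 2-methyl-2-butene, t-BuOH–THF–water) then gives acid 9.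

**Further compounds**

F1 | step 8 | dilithium dianion of ethyl acetoacetate | [Li+].[Li+].C=C([O-])C=C([O-])OCC
F2 | step 8 | ethyl 3-oxohexacosanoate | CCCCCCCCCCCCCCCCCCCCCCCC(=O)CC(=O)OCC
F3 | step 6 | N-methoxy-N-methyl-4-oxo-6-tricosyl-4H-pyran-2-carboxamide | CON(C)C(=O)c1cc(=O)cc(CCCCCCCCCCCCCCCCCCCCCCC)o1
F4 | step 6 | 2-propanoyl-6-tricosyl-4H-pyran-4-one | CCC(=O)c1cc(=O)cc(CCCCCCCCCCCCCCCCCCCCCCC)o1
F5 | step 6 | 4,4,4-trifluoro-2-methyl-1-(4-oxo-6-tricosyl-4H-pyran-2-yl)butane-1,3-dione (racemic) | CC(C(=O)C(F)(F)F)C(=O)c1cc(=O)cc(CCCCCCCCCCCCCCCCCCCCCCC)o1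
F6 | step 2 | 1,1-diethoxynonacosane-2,4,6-trione | CCCCCCCCCCCCCCCCCCCCCCCC(=O)CC(=O)CC(=O)C(OCC)OCC
F7 | step 2 | 4-oxo-6-tricosyl-4H-pyran-2-carbaldehyde | CCCCCCCCCCCCCCCCCCCCCCCc1cc(=O)cc(C=O)o1
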